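The runs come from a simulation for an exercise, noise included.

Percent hides what the isomer of the product does, so I count it in mol per litre. The flask is the cedar run followed on.

| flask | starting material | other conformer | protic impurity | remark | time |
|---|---|---|---|---|---|
| cedar | 0.20 M | 0.020 M | 0.020 M | the very flask that is asked about, followed so far |  |
| ash | 0.13 M | 0.020 M | 0.020 M | run made earlier |  |
| flask | 0.20 M | 0.0200 M | 0.0200 M |  | 50 min |

- cedar (time / min: isomer of the product / %, target / %): 0.333: 4.5, 43.0; 0.667: 4.7, 66.4; 1.50: 5.4, 86.6; 4.00: 5.8, 91.9
- ash (time / min: isomer of the product / %, target / %): 4.00: 6.9, 90.8; 12.0: 7.7, 91.1; 25.0: 7.7, 90.9; 40.0: 7.3, 90.8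

(scatter of a reading: 0.3 percentage points)

1. ratio of isomer of the product to target at 0.60 s
2. ratio of isomer of the product to target at 50 min

1. I take the target in cedar as first order towards its last reading, 91.9 %. The first reading then gives a rate constant k = 1.89 min⁻¹ and a time constant τ = 0.528 min. The curve leaves zero steeply, reaching 1.74 % at 0.60 s. It bends near τ at 58.1 % and stands at 86.5 % at 1.50 min, against a reading of 86.6 %.

2. The isomer in cedar already reads 4.5 % at 0.333 min. From there to 4.00 min it gains s = 0.0266 per unit of target, a selectivity factor. Carried back to zero target, that line leaves a burst b = 0.00739 M.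

3. I assume the burst comes from the charged other conformer and follow one molecule of it. Then b over that charge gives 0.369: the burst share φ, the chance that such a molecule ends as isomer of the product.

4. For ash, φ and s give 7.34 %, and its readings run from 6.9 % to 7.7 %, with a scatter of 0.3 percentage points.

5. My ratio for the flask at 50 min is the level of cedar, 0.0631. At 0.60 s the burst is unresolved, so I commit to a ceiling of 1.93 and no value.

6. The forecast gives 0.6 at 0.60 s, a value it calls “very uncertain”, and 0.069 at 50 min, which it reaches by adding the late gain of ash to cedar. Its late ratio is higher than mine.

The flask gives 0.184 at 0.60 s, lower than the forecast, and 0.0627 at 50 min, with target at 91.8 % and isomer of the product at 5.76 %.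

    starting material ⇌ other conformer (K = 0.0220, k = 0.00220 s⁻¹)
    starting material → target (k = 0.0310 s⁻¹)
    other conformer → isomer of the product (k = 0.0590 s⁻¹)
    starting material + target → side product (k = 0.00370 M⁻¹ s⁻¹)
    other conformer + protic impurity → quenched substrate (k = 0.0880 M⁻¹ s⁻¹)

For a neighbour flask charged with 0.0080 M of other conformer, φ and s reckon the isomer of the product at 3.91 %; that neighbour flask holds 3.88 % at 50.0 min.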